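**Strategy.** The oxane ring (O1, C2, C3, C4, C5, C6) is disconnected at the C2–O1–C6 link: O1 is inserted late into the C2–C6 bond of a 2-bromo-4-alkylcyclopentanone by Baeyer–Villiger oxidation. The bromine on C3, next to the carbonyl carbon C2, forces C6 to migrate, so one operation fixes ring size, the O1–C6 bond and the regiochemistry, with C3 and C5 carried through. The ketone comes from a cyclopent-3-enyl ring whose two arms (C2/C6 and C3/C4) are equivalent until a catalytic bromide opening of its epoxide sets C3 and C5 together. The side-chain tertiary chloride stems from Sharpless epoxidation and chloride inversion; methyl addition to the lactone then gives the hemiketal under thermodynamic control.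

Key step: step 11

Remark on the chemistry: O1 and C2–C6 are the oxane atoms of the target throughout. The hemiketal carbon C2 is assumed to equilibrate through the open δ-hydroxy ketone, so its configuration is set thermodynamically. In step 9 the ligand antipode is the one that leads to the (1S,2S)-bromohydrin.

**Step 1**
Reactants: 1 cyclopent-3-ene-1-carboxylic acid
Product: 2 1-(cyclopent-3-en-1-yl)ethan-1-one
Conditions: MeLi (2.2 equiv), Et2O, 0 °C to rt; inverse quench into cold 1 M HCl
Reagents that add atoms: methyllithium, [Li]C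
Why: Methyl ketone synthesis from a carboxylic acid with two equivalents of an organolithium, in which the lithium carboxylate takes up only one further equivalent before the quench; no stereocentre is involved.

**Step 2**
Reactants: 2 1-(cyclopent-3-en-1-yl)ethan-1-one
Product: 3 ethyl (2E)-3-(cyclopent-3-en-1-yl)but-2-enoate
Conditions: (EtO)2P(O)CH2CO2Et, NaH, THF, 0 °C to 60 °C
Reagents that add atoms: triethyl phosphonoacetate, CCOC(=O)CP(=O)(OCC)OCC
Why: Horner–Wadsworth–Emmons olefination of a methyl ketone should place the branched cyclopentenyl group trans to the ester (E), the minor Z isomer being removed by chromatography.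

**Step 3**
Reactants: 3 ethyl (2E)-3-(cyclopent-3-en-1-yl)but-2-enoate
Product: 4 (2E)-3-(cyclopent-3-en-1-yl)but-2-en-1-ol
Conditions: DIBAL-H (2.2 equiv), CH2Cl2, −78 °C; Rochelle salt
Reagents that add atoms: none
Why: 1,2-Reduction of an enoate with DIBAL-H at low temperature gives the allylic alcohol without touching either C=C bond or the alkene geometry.

**Step 4**
Reactants: 4 (2E)-3-(cyclopent-3-en-1-yl)but-2-en-1-ol
Product: 5 [(2R,3R)-3-(cyclopent-3-en-1-yl)-3-methyloxiran-2-yl]methanol
Conditions: Ti(OiPr)4 (10 mol%), D-(−)-diethyl tartrate (12 mol%), t-BuOOH, 4 Å MS, CH2Cl2, −20 °C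
Reagents that add atoms: tert-butyl hydroperoxide, CC(C)(C)OO
Why: Sharpless asymmetric epoxidation is directed by the allylic hydroxyl, so the ring alkene is left alone, and the D-tartrate catalyst should deliver oxygen to the face of this (E)-3,3-disubstituted allylic alcohol that gives the (2R,3R)-epoxide.

**Step 5**
Reactants: 5 [(2R,3R)-3-(cyclopent-3-en-1-yl)-3-methyloxiran-2-yl]methanol
Product: 6 (2R,3S)-3-chloro-3-(cyclopent-3-en-1-yl)butane-1,2-diol
Conditions: ClTi(OiPr)3 (1.5 equiv), CH2Cl2, 0 °C to rt; aq. tartaric acid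
Reagents that add atoms: chlorotitanium triisopropoxide, CC(C)O[Ti](Cl)(OC(C)C)OC(C)C
Why: Titanium-assisted ring opening of a 2,3-epoxy alcohol by chloride should occur at the tertiary C3 (chelation of titanium by the C1 hydroxyl and the epoxide oxygen, better cation stabilisation at C3) by backside attack, so C3 is inverted to the (S)-tertiary chloride while C2 is untouched.

**Step 6**
Reactants: 6 (2R,3S)-3-chloro-3-(cyclopent-3-en-1-yl)butane-1,2-diol
Product: 7 (2S)-2-chloro-2-(cyclopent-3-en-1-yl)propanal
Conditions: NaIO4, THF/H2O, 0 °C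
Reagents that add atoms: none
Why: Malaprade glycol cleavage removes C1 as formaldehyde and leaves an α-chloro aldehyde whose α-carbon is quaternary and therefore cannot epimerise.

**Step 7**
Reactants: 7 (2S)-2-chloro-2-(cyclopent-3-en-1-yl)propanal
Product: 8 4-[(2S,3E)-4-bromo-2-chlorobut-3-en-2-yl]cyclopent-1-ene
Conditions: CHBr3 (2 equiv), anhydrous CrBr2 (6 equiv), THF, 0 °C to rt
Reagents that add atoms: bromoform, BrC(Br)Br
Why: Takai olefination with the geminal dichromium reagent from bromoform should give the (E)-bromoalkene, the all-bromide chromium source avoiding Br/Cl exchange and the fast carbonyl addition outrunning reduction of the hindered tertiary C–Cl bond.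

**Step 8**
Reactants: 8 4-[(2S,3E)-4-bromo-2-chlorobut-3-en-2-yl]cyclopent-1-ene
Product: 9 (1R,3s,5S)-3-[(2S,3E)-4-bromo-2-chlorobut-3-en-2-yl]-6-oxabicyclo[3.1.0]hexane (epoxide oxygen trans to the side chain)
Conditions: mCPBA, NaHCO3, CH2Cl2, 0 °C
Reagents that add atoms: 3-chloroperbenzoic acid, OOC(=O)c1cccc(Cl)c1
Why: Prilezhaev epoxidation should take place only at the cyclopentene (the bromoalkene is electron-poor and hindered) and on the face anti to the bulky quaternary substituent, giving the trans epoxide whose two oxirane carbons are still equivalent arms.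

**Step 9**
Reactants: 9 (1R,3s,5S)-3-[(2S,3E)-4-bromo-2-chlorobut-3-en-2-yl]-6-oxabicyclo[3.1.0]hexane
Product: 11 (1S,2S,4S)-2-bromo-4-[(2S,3E)-4-bromo-2-chlorobut-3-en-2-yl]cyclopentan-1-ol, via trimethylsilyl ether 10 (not isolated)
Conditions: zirconium–homochiral triisopropanolamine catalyst (5 mol%), allyl bromide (excess), TMSN3 (1.1 equiv), PhCl, rt; then 1 M HCl, THF, 0 °C
Reagents that add atoms: allyl bromide, C=CCBr (source of Br); azidotrimethylsilane, C[Si](C)(C)N=[N+]=[N-] (silyl group of 10 only)
Why: Zirconium–trialkanolamine-catalysed enantiotopos-selective opening of a meso-type epoxide by bromide is an anti SN2 process, so catalyst-controlled attack at the (R)-configured oxirane carbon places bromine cis to the side chain with inversion, leaves the trans carbinol, and at the same stroke makes the ring carbon bearing the side chain a defined stereocentre.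

**Step 10**
Reactants: 11 (1S,2S,4S)-2-bromo-4-[(2S,3E)-4-bromo-2-chlorobut-3-en-2-yl]cyclopentan-1-ol
Product: 12 (2S,4S)-2-bromo-4-[(2S,3E)-4-bromo-2-chlorobut-3-en-2-yl]cyclopentan-1-one
Conditions: Dess–Martin periodinane, NaHCO3, CH2Cl2, 0 °C to rt; used without storage
Reagents that add atoms: none
Why: Dess–Martin oxidation under buffered, non-basic conditions should give the α-bromo ketone without enolisation, so the bromine stays cis to the side chain.

**Step 11**
Reactants: 12 (2S,4S)-2-bromo-4-[(2S,3E)-4-bromo-2-chlorobut-3-en-2-yl]cyclopentan-1-one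
Product: 14 (3S,5R)-3-bromo-5-[(2S,3E)-4-bromo-2-chlorobut-3-en-2-yl]oxan-2-one, via Criegee adduct 13 (not isolated)
Conditions: mCPBA (2.5 equiv), NaHCO3, CH2Cl2, rt
Reagents that add atoms: 3-chloroperbenzoic acid, OOC(=O)c1cccc(Cl)c1
Why: The peracid adds to the carbonyl carbon C2 of 12 to give Criegee adduct 13, in which the C2–C6 bond, antiperiplanar to the O–O bond, shifts from C2 to oxygen with loss of 3-chlorobenzoate (Baeyer–Villiger oxidation; closest precedent: oxidation of 2-halocycloalkanones, where the unhalogenated α-carbon migrates). No cyclisation is involved: the six-membered ring O1–C2–C3–C4–C5–C6 arises by enlargement of the five-membered carbocycle through this 1,2-carbon-to-oxygen shift, O1 being inserted between C2 and C6. No new stereocentre is formed; C3 and C5 do not take part and the migrating C6 is a methylene group, so the cis relation of bromine and side chain is carried over unchanged. The step needs regioselectivity (C6, not C3, must migrate), which the electron-withdrawing bromine on C3 secures by lowering the migratory aptitude of that carbon, and chemoselectivity over C=C, secured because the only remaining alkene is an electron-poor bromoalkene next to a quaternary carbon. The bicarbonate buffer keeps the α-bromo ketone and the α-bromo lactone from enolising.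

**Step 12**
Reactants: 14 (3S,5R)-3-bromo-5-[(2S,3E)-4-bromo-2-chlorobut-3-en-2-yl]oxan-2-one
Product: 15 (2R,3S,5R)-3-bromo-5-[(2S,3E)-4-bromo-2-chlorobut-3-en-2-yl]-2-methyloxan-2-ol
Conditions: MeLi/CeCl3 (1.2 equiv, premixed), THF, −78 °C; sat. aq. NH4Cl added at −78 °C
Reagents that add atoms: methyllithium, [Li]C
Why: Organocerium addition to a δ-lactone should stop at the lactol because the tetrahedral alkoxide persists at −78 °C and the weakly basic reagent avoids enolisation or halogen–metal exchange at the α-bromo carbon; C2 is then set by ring–chain equilibration to the anomer with axial OH (anomeric effect) and equatorial CH3, which is (2R).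

**Compound list**
1 | cyclopent-3-ene-1-carboxylic acid | OC(=O)C1CC=CC1 | starting material
2 | 1-(cyclopent-3-en-1-yl)ethan-1-one | CC(=O)C1CC=CC1 | intermediate
3 | ethyl (2E)-3-(cyclopent-3-en-1-yl)but-2-enoate | CCOC(=O)/C=C(\C)C1CC=CC1 | intermediate
4 | (2E)-3-(cyclopent-3-en-1-yl)but-2-en-1-ol | OC/C=C(\C)C1CC=CC1 | intermediate
5 | [(2R,3R)-3-(cyclopent-3-en-1-yl)-3-methyloxiran-2-yl]methanol | C[C@@]1(O[C@@H]1CO)C2CC=CC2 | intermediate
6 | (2R,3S)-3-chloro-3-(cyclopent-3-en-1-yl)butane-1,2-diol | C[C@@](Cl)([C@H](O)CO)C1CC=CC1 | intermediate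
7 | (2S)-2-chloro-2-(cyclopent-3-en-1-yl)propanal | C[C@@](Cl)(C=O)C1CC=CC1 | intermediate
8 | 4-[(2S,3E)-4-bromo-2-chlorobut-3-en-2-yl]cyclopent-1-ene | C[C@@](Cl)(/C=C/Br)C1CC=CC1 | intermediate
9 | (1R,3s,5S)-3-[(2S,3E)-4-bromo-2-chlorobut-3-en-2-yl]-6-oxabicyclo[3.1.0]hexane, oxygen trans to side chain | C[C@@](Cl)(/C=C/Br)[C@H]1C[C@@H]2O[C@@H]2C1 | intermediate
10 | {[(1S,2S,4S)-2-bromo-4-[(2S,3E)-4-bromo-2-chlorobut-3-en-2-yl]cyclopentyl]oxy}trimethylsilane | C[C@@](Cl)(/C=C/Br)[C@H]1C[C@H](O[Si](C)(C)C)[C@@H](Br)C1 | intermediate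
11 | (1S,2S,4S)-2-bromo-4-[(2S,3E)-4-bromo-2-chlorobut-3-en-2-yl]cyclopentan-1-ol | C[C@@](Cl)(/C=C/Br)[C@H]1C[C@H](O)[C@@H](Br)C1 | intermediate
12 | (2S,4S)-2-bromo-4-[(2S,3E)-4-bromo-2-chlorobut-3-en-2-yl]cyclopentan-1-one | C[C@@](Cl)(/C=C/Br)[C@H]1CC(=O)[C@@H](Br)C1 | intermediate
13 | (2S,4S)-2-bromo-4-[(2S,3E)-4-bromo-2-chlorobut-3-en-2-yl]-1-hydroxycyclopentyl 3-chloroperbenzoate (Criegee adduct, C1 unspecified) | C[C@@](Cl)(/C=C/Br)[C@H]1CC(O)(OOC(=O)c2cccc(Cl)c2)[C@@H](Br)C1 | intermediate
14 | (3S,5R)-3-bromo-5-[(2S,3E)-4-bromo-2-chlorobut-3-en-2-yl]oxan-2-one | C[C@@](Cl)(/C=C/Br)[C@H]1COC(=O)[C@@H](Br)C1 | intermediate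
15 | (2R,3S,5R)-3-bromo-5-[(2S,3E)-4-bromo-2-chlorobut-3-en-2-yl]-2-methyloxan-2-ol | C[C@@](Cl)(/C=C/Br)[C@H]1CO[C@@](C)(O)[C@@H](Br)C1 | target

**Total step count:** 12. **Longest linear sequence:** 12 steps (from 1).

**Steps most likely to fail**

Step 9. The catalyst may fail to distinguish the two oxirane carbons of a substrate that already carries a remote stereocentre, or azide may compete with bromide as the nucleophile. Fallback: setting out from epoxide 9, an unselective anti opening with Li2NiBr4 (THF, 0 °C) should give bromohydrin 11 together with its ring-mirror diastereomer (1R,2R,4R)-2-bromo-4-[(2S,3E)-4-bromo-2-chlorobut-3-en-2-yl]cyclopentan-1-ol F1. A lipase (Burkholderia cepacia lipase, vinyl acetate, MTBE) is expected, from its usual preference for (R)-configured carbinols of trans-2-halocycloalkanols, to acylate only F1 to (1R,2R,4R)-2-bromo-4-[(2S,3E)-4-bromo-2-chlorobut-3-en-2-yl]cyclopentyl acetate F2. The unreacted alcohol is separated by chromatography and the route is rejoined at compound 11.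

Step 12. Deprotonation at the α-bromo carbon, halogen–metal exchange, a second addition after ring opening, or displacement of bromide by the liberated C6 alkoxide may compete with clean mono-addition. Fallback: setting out from lactone 14, carbonyl methylenation with dimethyltitanocene (Petasis reagent, toluene, 65 °C, dark) should give the enol ether (3S,5R)-3-bromo-5-[(2S,3E)-4-bromo-2-chlorobut-3-en-2-yl]-2-methylideneoxane F3. It is not stored but hydrated at once (PPTS, wet THF, 0 °C) by protonation at the CH2 terminus and capture of the oxocarbenium ion by water, which rejoins the route at compound 15.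

Step 5. Ionisation at the hindered tertiary carbon may erode the inversion, or a 1,2-shift (semipinacol) or attack at C2 may intervene. Fallback: setting out from allylic alcohol 4, a titanium/chiral Schiff base-catalysed enantioselective dichlorination (t-BuOCl, ClTi(OiPr)3, hexanes, −20 °C) should add chlorine anti across the alkene, with chloride on the tertiary carbon, to give (2R,3S)-2,3-dichloro-3-(cyclopent-3-en-1-yl)butan-1-ol F4. K2CO3 in MeOH closes the 2-chloro-1-ol to (2S)-2-[(1S)-1-chloro-1-(cyclopent-3-en-1-yl)ethyl]oxirane F5, and periodic acid (H5IO6, THF/H2O) cleaves this terminal epoxide to the aldehyde, rejoining the route at compound 7.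

**Further compounds**
F1 | step 9 | (1R,2R,4R)-2-bromo-4-[(2S,3E)-4-bromo-2-chlorobut-3-en-2-yl]cyclopentan-1-ol | C[C@@](Cl)(/C=C/Br)[C@H]1C[C@@H](Br)[C@H](O)C1
F2 | step 9 | (1R,2R,4R)-2-bromo-4-[(2S,3E)-4-bromo-2-chlorobut-3-en-2-yl]cyclopentyl acetate | C[C@@](Cl)(/C=C/Br)[C@H]1C[C@@H](Br)[C@H](OC(C)=O)C1
F3 | step 12 | (3S,5R)-3-bromo-5-[(2S,3E)-4-bromo-2-chlorobut-3-en-2-yl]-2-methylideneoxane | C[C@@](Cl)(/C=C/Br)[C@H]1COC(=C)[C@@H](Br)C1
F4 | step 5 | (2R,3S)-2,3-dichloro-3-(cyclopent-3-en-1-yl)butan-1-ol | C[C@@](Cl)([C@H](Cl)CO)C1CC=CC1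
F5 | step 5 | (2S)-2-[(1S)-1-chloro-1-(cyclopent-3-en-1-yl)ethyl]oxirane | C[C@@](Cl)([C@@H]1CO1)C2CC=CC2
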